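**Conventions.** Compounds are numbered 1–22 as in the steps and the compound list. Atoms carry the oxolane numbering of the target: O1, C2, C3, C4, C5 and the exocyclic carbinol carbon C1'. Ar = 4-(benzyloxy)-3-methoxyphenyl. CIP descriptors at C3 and C1' change along the route without any change in spatial arrangement, because neighbouring groups change rank; the SMILES strings are authoritative.

## Analysis of the target

The target (22) is a 2,3,4-trisubstituted oxolane. O1 lies between C2 and C5; C2 carries the benzylic carbinol C1' with one guaiacyl (4-hydroxy-3-methoxyphenyl) ring, C3 the second guaiacyl ring, C4 a hydroxyl, and C5 is a methylene. The four contiguous stereocentres are C2 (S), C3 (R), C4 (S) and C1' (R). The three ring substituents are all cis, and the C1' hydroxyl is anti to O1 when the chain aryl–C1'–C2–C3 is drawn as a zigzag. The all-cis triad is the crowded, thermodynamically disfavoured arrangement, and C3 is benzylic, so it would epimerise if it ever lay next to a carbonyl group. The sensitive groups are the two free phenols, the electron-rich arenes, and the C1' alcohol, which ionises in acid and can be lost on hydrogenolysis. The strategy rests on O1: removing it and joining C2 to C5 leaves a cyclobutanone with its carbonyl at C5. In that ring the cis C2/C3 pair is the imprint of a Z alkene and C4–C5 that of a ketene. After oxygen insertion the C5 carbonyl is the handle for bringing the hydroxyl to C4.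

## Retrosynthetic reasoning

Protecting groups (22 from 21 from 20). The phenols are carried as benzyl ethers, which survive base, hydride, peracid and zinc, and are removed last by neutral hydrogenolysis of 21. The C1' oxygen is carried as a triisopropylsilyl ether and freed from 20 with fluoride, because acid would ionise C1'. The bulky silyl group also acts as the face-directing group in the cycloaddition and resists migration to a neighbouring oxygen.

C5 methylene (20 from 18 from 17). The C5 methylene of 20 is traced back to the lactone carbonyl of 17. A Lewis-acid and silane reduction of a lactol is avoided because it endangers the benzylic silyl ether. Instead the lactone is reduced by hydride to triol 18 and the ring is closed again by displacement at C5, which is not stereogenic, by the C2 hydroxyl. C2 therefore keeps its configuration; the forward step has to tell the primary hydroxyl from two secondary ones.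

C4–O bond (17 from 16 from 14). The C4 oxygen is disconnected using the C5 carbonyl: C4 is the only enolisable position, so C3 is never at risk. An electrophilic oxygen enters the enolate of 14 anti to the C3 aryl group and gives the trans alcohol 16. The cis arrangement therefore needs one inversion, placed at this α-carbonyl carbon where SN2 displacement is easiest, and that gives ester 17.

C–Cl bonds (14 from 13). The two chlorines at C4 in 13 are activating groups left by the ketene and are removed reductively.

Key disconnection (13 from 11). The O1–C2 and O1–C5 bonds are cut, which removes O1 and leaves cyclobutanone 11. The cut is made here because a 1,2-shift of C2 from carbon to oxygen passes the C2 configuration on unchanged. The heterocycle is thereby reduced to a carbocycle that forms in one step from an alkene. The forward reaction must insert oxygen on the C2 side of the carbonyl and not on the CCl2 side.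

Four-membered ring (11 from 8 and 9). Cutting C2–C5 and C3–C4 gives the Z alkene 8 and dichloroketene 10, made from 9. The forward reaction has to join CCl2 to the benzylic C3, add suprafacially so that Z becomes cis, and choose one alkene face under the control of C1'.

Alkene and carbinol (8 from 7 from 6 from 4 and 1; 4 from 1 and 2). The Z alkene comes from alkyne 7 by syn semihydrogenation and 7 from alcohol 6 by silylation. Cutting C1'–C2 of 6 gives alkyne 4 and aldehyde 1. An enantioselective alkynylation sets C1', the only reagent-controlled stereocentre; all others are relayed from it. Alkyne 4 comes from 1 by one-carbon homologation with 2, so both aryl rings derive from the same aldehyde.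

## Alternatives that were turned down

Alternative 1: C2–C3 by carbene C–H insertion.
- Disconnection and key step: the acyclic α-aryl α-diazo ketone A1 already has O1 joining C2 and C5 and a carbonyl at C4. A dirhodium carboxylate would generate the carbene at C3, which inserts into a C2–H bond and closes oxolanone A2 by 1,5-insertion.
- For it: C2–H is activated by O1, and an aryl/acyl carbene is selective. Hydride reduction of the C4 ketone of A2 from the face away from the C3 aryl gives the cis alcohol directly. On this point it is stronger than the chosen route, which needs a hydroxylation and an inversion.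
- Against it: C2 and C3 are created together with nothing enforcing the cis relation. A2 is an α-aryl ketone in which C3 lies between arene and carbonyl, so it can epimerise to the trans isomer. The choice between the two C2–H bonds rests on acyclic induction from C1'. Attack of O1 on the carbene, insertion into the more activated C1'–H bond and addition to the arenes all compete.
- Comparison: the step count is similar once A1 is assembled. The chosen route instead sets C2/C3 stereospecifically from alkene geometry and never places C3 next to a carbonyl.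

Alternative 2: O1–C2 and C2–C3 by oxetane ring expansion.
- Disconnection and key step: the cis oxetane A3 supplies O1, C3, C4 and C5; the diazo ketone A4 supplies C2 and C1'. A copper carbene from A4 is captured by the oxetane oxygen, and the benzylic C3 shifts from oxygen to C2 to give A5.
- For it: it is the most convergent plan. The C3/C4 cis relation is preset in A3, and the C1' ketone of A5 allows a chelation-controlled reduction to the anti carbinol. It is stronger than the chosen route in step economy.
- Against it: the 1,2-shift of an electron-rich benzylic carbon has radical-pair or ion-pair character, so retention at C3 is not assured. C2 must form cis to the C3 aryl, the more hindered outcome, with no controlling element. The metal can open the 2-aryloxetane at its benzylic C–O bond. A3 as a single cis enantiomer needs its own synthesis.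
- Comparison: the chosen route is longer, but each relation comes from a stereospecific event: syn hydrogenation, suprafacial cycloaddition, retentive migration and SN2 inversion.

Alternative 3: C2–C3 and O1–C5 by allylsilane–aldehyde annulation.
- Disconnection and key step: the Z cinnamylsilane A6 supplies C3, C4 and C5; the α-silyloxy aldehyde A7 supplies C2 and C1'. Under a Lewis acid C3 attacks the aldehyde, silicon shifts from C5 to C4 and the alkoxide closes on C5 to give A8. Oxidation of the C4–Si bond with retention would then deliver the C4 hydroxyl.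
- For it: the ring and three stereocentres form in one step, anti addition across the Z alkene gives the C3/C4 cis relation, and C4 needs no inversion. It is the shortest plan and stronger than the chosen route at C4.
- Against it: the attacking carbon C3 is the hindered aryl-bearing terminus, and attack through C4 to leave a para-alkoxybenzyl cation at C3 is a competing regiochemistry. A phenyldimethylsilyl group tends to be lost (simple allylation) instead of migrating. The C2/C1' relation depends on Felkin against chelation control, and A7 racemises easily. The Lewis acid threatens the benzylic silyl ether. The silicon oxidation needs electrophilic attack on the silicon-bound phenyl ring, which must compete with two far more electron-rich arenes.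
- Comparison: the chosen route costs more steps and an inversion at C4, but uses no Lewis acid on the ionisable benzylic ether and no electrophilic oxidation.

Key step: step 6

Assumption (remark on the chemistry): in step 5 dichloroketene 10 is taken to attack alkene 8, held by allylic 1,3-strain with C1'–H in the alkene plane, on the face turned away from the triisopropylsilyloxy group, the sense in which peracids and OsO4 add to Z allylic silyl ethers; the opposite outcome is covered by the fallback to step 5.

## Route

Step 1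
Reactants: 1 4-(benzyloxy)-3-methoxybenzaldehyde; 2 dimethyl (1-diazo-2-oxopropyl)phosphonate
Product: 4 1-(benzyloxy)-4-ethynyl-2-methoxybenzene, via dimethyl (diazomethyl)phosphonate 3 (not isolated)
Conditions: K2CO3, MeOH, 0 °C to rt
Reagents that add atoms: none
Why: Ohira–Bestmann (Seyferth–Gilbert) homologation: methoxide cleaves the acetyl group of 2 to give the anion of 3, which olefinates the aldehyde; loss of N2 and a 1,2-hydrogen shift of the alkylidene carbene give the terminal alkyne. The benzyl ether is inert to K2CO3 in methanol.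

Step 2
Reactants: 4 1-(benzyloxy)-4-ethynyl-2-methoxybenzene; 1 4-(benzyloxy)-3-methoxybenzaldehyde
Product: 6 (1R)-1,3-bis(Ar)prop-2-yn-1-ol, via ethyl(arylethynyl)zinc 5 (not isolated)
Conditions: 4 (2 equiv), Et2Zn, toluene, reflux; then (S)-BINOL (20 mol %), Ti(OiPr)4 (50 mol %), CH2Cl2, 1, rt; aq. NH4Cl
Reagents that add atoms: none
Why: Catalytic asymmetric alkynylzinc addition to an aromatic aldehyde under BINOL–Ti(OiPr)4 control (Pu-type alkynylation): 5, formed from 4 and Et2Zn, is transferred within the chiral titanium complex to one face of 1. (S)-BINOL is expected to direct the alkynyl group to the Si face and so set C1' as R; the configuration is to be confirmed by Mosher ester analysis and (R)-BINOL used should the sense be the reverse.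

Step 3
Reactants: 6 (1R)-1,3-bis(Ar)prop-2-yn-1-ol
Product: 7 (1R)-1,3-bis(Ar)prop-2-yn-1-yl triisopropylsilyl ether
Conditions: TIPSOTf, 2,6-lutidine, CH2Cl2, −78 to 0 °C
Reagents that add atoms: triisopropylsilyl trifluoromethanesulfonate, CC(C)[Si](OS(=O)(=O)C(F)(F)F)(C(C)C)C(C)C
Why: Silylation of a hindered secondary alcohol with a silyl triflate and a hindered pyridine base; C1' is not touched and the low temperature keeps the propargylic benzylic C–O bond from ionising.

Step 4
Reactants: 7 (1R)-1,3-bis(Ar)prop-2-yn-1-yl triisopropylsilyl ether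
Product: 8 (1S,2Z)-1,3-bis(Ar)prop-2-en-1-yl triisopropylsilyl ether
Conditions: H2 (1 atm), Pd/CaCO3 poisoned with Pb(OAc)2 (Lindlar catalyst), quinoline, EtOAc, rt
Reagents that add atoms: none
Why: Lindlar semihydrogenation: syn delivery of one equivalent of H2 on lead-poisoned palladium gives the Z alkene; quinoline restrains over-reduction and the aryl benzyl ethers are not cleaved on this catalyst. C1' keeps its arrangement; only its descriptor changes.

Step 5
Reactants: 8 (1S,2Z)-1,3-bis(Ar)prop-2-en-1-yl triisopropylsilyl ether; 9 trichloroacetyl chloride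
Product: 11 (3R,4S)-3-Ar-4-[(S)-Ar(triisopropylsilyloxy)methyl]-2,2-dichlorocyclobutan-1-one (3,4-cis), via dichloroketene 10 (not isolated)
Conditions: Zn–Cu couple, Et2O–DME, 9 added slowly, rt
Reagents that add atoms: none
Why: Ketene–alkene [2+2] cycloaddition with dichloroketene made by zinc dehalogenation of 9: the addition is suprafacial on the alkene, so the Z geometry becomes the cis C2/C3 relation, and the electrophilic ketene carbon bonds to C2 while CCl2 closes on the benzylic C3 that best carries the developing positive charge, as with styrenes. With C1'–H in the alkene plane the ketene is expected to enter on the face remote from the triisopropylsilyloxy group, which fixes C2 and C3 relative to C1'; DME ties up the ZnCl2 formed.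

Step 6
Reactants: 11 (3R,4S)-3-Ar-4-[(S)-Ar(triisopropylsilyloxy)methyl]-2,2-dichlorocyclobutan-1-one
Product: 13 (4S,5S)-4-Ar-5-[(R)-Ar(triisopropylsilyloxy)methyl]-3,3-dichlorooxolan-2-one (4,5-cis), via Criegee adduct 12 (not isolated)
Conditions: mCPBA, NaHCO3, CH2Cl2, 0 °C to rt
Reagents that add atoms: 3-chloroperoxybenzoic acid, OOC(=O)c1cccc(Cl)c1
Why: This is a Baeyer–Villiger oxidation of an α,α-dichlorocyclobutanone, the closest known reaction type being the peracid oxidation of dichloroketene cycloadducts to dichlorolactones. The peracid adds to the strained, chlorine-activated carbonyl C5 to give the tetrahedral Criegee adduct 12. Its O–O bond then breaks as C2 shifts from C5 to the proximal peroxide oxygen in one concerted step, the migrating C2–C5 bond lying antiperiplanar to the O–O bond; this makes the O1–C2 bond, leaves O1 bonded to C5 and releases 3-chlorobenzoate. The oxolanone ring is thus closed by insertion of one oxygen atom into the carbocycle and not by an exo or endo cyclisation, a four- to five-membered ring expansion driven by loss of cyclobutanone strain. No stereocentre is created: C2 migrates with retention, so the cis C2/C3 relation from the Z alkene and the C1' configuration pass unchanged into 13. The selectivity needed is regiochemical, C2 against C4, and the substrate secures it, because the CCl2 carbon cannot carry the partial positive charge of a migrating group whereas C2 is a secondary alkyl carbon. The activated ketone reacts much faster than the electron-rich arenes, and the bicarbonate buffer protects the silyl ether and keeps 13 from losing HCl.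

Step 7
Reactants: 13 (4S,5S)-4-Ar-5-[(R)-Ar(triisopropylsilyloxy)methyl]-3,3-dichlorooxolan-2-one
Product: 14 (4S,5S)-4-Ar-5-[(R)-Ar(triisopropylsilyloxy)methyl]oxolan-2-one
Conditions: Zn dust, AcOH, THF, rt to 40 °C
Reagents that add atoms: none
Why: Reductive dehalogenation of an α,α-dichloro carbonyl compound by zinc: two successive two-electron reductions through zinc enolates that acetic acid protonates at C4. C2 and C3 are not α to the carbonyl and keep their configuration; benzyl and triisopropylsilyl ethers tolerate the mild acid.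

Step 8
Reactants: 14 (4S,5S)-4-Ar-5-[(R)-Ar(triisopropylsilyloxy)methyl]oxolan-2-one
Product: 16 (3R,4R,5S)-4-Ar-3-hydroxy-5-[(R)-Ar(triisopropylsilyloxy)methyl]oxolan-2-one (3-OH trans to 4-Ar), via potassium enolate 15 (not isolated)
Conditions: KN(SiMe3)2, THF, −78 °C; 2-(phenylsulfonyl)-3-phenyloxaziridine, −78 °C; aq. NH4Cl
Reagents that add atoms: 2-(phenylsulfonyl)-3-phenyloxaziridine (Davis oxaziridine), O=S(=O)(c1ccccc1)N1OC1c1ccccc1
Why: Davis enolate hydroxylation: the potassium enolate 15 attacks the oxaziridine oxygen through C4. The oxidant approaches the planar enolate on the face opposite the adjacent C3 aryl group and the cis C2 side chain, so the new hydroxyl is placed trans to the aryl group; the potassium counter-ion avoids addition of the enolate to the sulfonimine by-product.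

Step 9
Reactants: 16 (3R,4R,5S)-4-Ar-3-hydroxy-5-[(R)-Ar(triisopropylsilyloxy)methyl]oxolan-2-one
Product: 17 (3S,4S,5S)-4-Ar-2-oxo-5-[(R)-Ar(triisopropylsilyloxy)methyl]oxolan-3-yl 4-nitrobenzoate (all-cis)
Conditions: 4-nitrobenzoic acid, PPh3, DIAD, THF, 0 °C to rt
Reagents that add atoms: 4-nitrobenzoic acid, OC(=O)c1ccc(cc1)[N+](=O)[O-]
Why: Mitsunobu esterification with SN2 inversion at C4, a position activated towards displacement by the adjacent lactone carbonyl; the acidic 4-nitrobenzoic acid favours the inversion pathway at this hindered carbinol. Elimination to the butenolide is disfavoured because C3–H is cis to the leaving group and cannot become antiperiplanar to it.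

Step 10
Reactants: 17 (3S,4S,5S)-4-Ar-2-oxo-5-[(R)-Ar(triisopropylsilyloxy)methyl]oxolan-3-yl 4-nitrobenzoate
Product: 18 (2S,3R,4S,5R)-3,5-bis(Ar)-5-(triisopropylsilyloxy)pentane-1,2,4-triol
Conditions: LiBH4, THF, 0 °C to rt; aq. NH4Cl
Reagents that add atoms: none
Why: Ester reduction by LiBH4: the lactone is opened to the C2/C5 diol and the nitrobenzoate is cleaved reductively, while the nitro group, the benzyl ethers and the silyl ether are left alone. No stereocentre is involved, and the bulky triisopropylsilyl group should not migrate from the C1' oxygen to the C2 oxygen.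

Step 11
Reactants: 18 (2S,3R,4S,5R)-3,5-bis(Ar)-5-(triisopropylsilyloxy)pentane-1,2,4-triol
Product: 20 (3S,4R,5S)-4-Ar-5-[(R)-Ar(triisopropylsilyloxy)methyl]oxolan-3-ol (all-cis), via primary tosylate 19 (not isolated)
Conditions: TsCl (1.1 equiv), pyridine, 0 °C to rt; then 60 °C
Reagents that add atoms: none
Why: Selective sulfonylation of the primary C5 hydroxyl followed by intramolecular Williamson-type etherification: the C2 hydroxyl displaces the tosylate at the non-stereogenic C5 in a 5-exo-tet closure, so C2 keeps its configuration. In pyridine no alkoxide is formed, which disfavours the competing epoxide closure by the C4 hydroxyl.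

Step 12
Reactants: 20 (3S,4R,5S)-4-Ar-5-[(R)-Ar(triisopropylsilyloxy)methyl]oxolan-3-ol
Product: 21 (3S,4R,5S)-4-Ar-5-[(R)-Ar(hydroxy)methyl]oxolan-3-ol
Conditions: Bu4NF, THF, rt to 40 °C
Reagents that add atoms: none
Why: Fluoride-induced cleavage of the silyl ether, driven by formation of the Si–F bond; the non-acidic medium avoids ionisation at the benzylic C1'.

Step 13
Reactants: 21 (3S,4R,5S)-4-Ar-5-[(R)-Ar(hydroxy)methyl]oxolan-3-ol
Product: 22 (3S,4R,5S)-5-[(R)-hydroxy(4-hydroxy-3-methoxyphenyl)methyl]-4-(4-hydroxy-3-methoxyphenyl)oxolan-3-ol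
Conditions: H2 (1 atm), Pd/C, EtOAc–EtOH, rt
Reagents that add atoms: none
Why: Hydrogenolysis of the two aryl benzyl ethers on palladium; the reaction is run in neutral solvent at ambient pressure and stopped at full conversion so that the benzylic C1'–OH bond, which reacts far more slowly, is retained.

## Compound list

1 | 4-(benzyloxy)-3-methoxybenzaldehyde (O-benzylvanillin) | COc1cc(C=O)ccc1OCc1ccccc1 | starting material
2 | dimethyl (1-diazo-2-oxopropyl)phosphonate | COP(=O)(OC)C(=[N+]=[N-])C(C)=O | starting material
3 | dimethyl (diazomethyl)phosphonate (formed as its anion) | COP(=O)(OC)C=[N+]=[N-] | intermediate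
4 | 1-(benzyloxy)-4-ethynyl-2-methoxybenzene | COc1cc(C#C)ccc1OCc1ccccc1 | intermediate
5 | ethyl{[4-(benzyloxy)-3-methoxyphenyl]ethynyl}zinc | CC[Zn]C#Cc1ccc(OCc2ccccc2)c(OC)c1 | intermediate
6 | (1R)-1,3-bis(Ar)prop-2-yn-1-ol | COc1cc(C#C[C@H](O)c2ccc(OCc3ccccc3)c(OC)c2)ccc1OCc1ccccc1 | intermediate
7 | {[(1R)-1,3-bis(Ar)prop-2-yn-1-yl]oxy}tri(propan-2-yl)silane | COc1cc(C#C[C@H](O[Si](C(C)C)(C(C)C)C(C)C)c2ccc(OCc3ccccc3)c(OC)c2)ccc1OCc1ccccc1 | intermediate
8 | {[(1S,2Z)-1,3-bis(Ar)prop-2-en-1-yl]oxy}tri(propan-2-yl)silane | COc1cc(/C=C\[C@H](O[Si](C(C)C)(C(C)C)C(C)C)c2ccc(OCc3ccccc3)c(OC)c2)ccc1OCc1ccccc1 | intermediate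
9 | trichloroacetyl chloride | O=C(Cl)C(Cl)(Cl)Cl | starting material
10 | dichloroketene | O=C=C(Cl)Cl | intermediate
11 | (3R,4S)-3-Ar-4-[(S)-Ar(triisopropylsilyloxy)methyl]-2,2-dichlorocyclobutan-1-one, 3,4-cis | COc1cc([C@H]2[C@@H]([C@H](O[Si](C(C)C)(C(C)C)C(C)C)c3ccc(OCc4ccccc4)c(OC)c3)C(=O)C2(Cl)Cl)ccc1OCc1ccccc1 | intermediate
12 | Criegee adduct: peroxy hemiketal of 11 at C5 with 3-chloroperoxybenzoic acid (configuration at C5 not defined) | COc1cc([C@H]2[C@@H]([C@H](O[Si](C(C)C)(C(C)C)C(C)C)c3ccc(OCc4ccccc4)c(OC)c3)C(O)(OOC(=O)c3cccc(Cl)c3)C2(Cl)Cl)ccc1OCc1ccccc1 | intermediate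
13 | (4S,5S)-4-Ar-5-[(R)-Ar(triisopropylsilyloxy)methyl]-3,3-dichlorooxolan-2-one, 4,5-cis | COc1cc([C@H]2[C@@H]([C@H](O[Si](C(C)C)(C(C)C)C(C)C)c3ccc(OCc4ccccc4)c(OC)c3)OC(=O)C2(Cl)Cl)ccc1OCc1ccccc1 | intermediate
14 | (4S,5S)-4-Ar-5-[(R)-Ar(triisopropylsilyloxy)methyl]oxolan-2-one | COc1cc([C@H]2[C@@H]([C@H](O[Si](C(C)C)(C(C)C)C(C)C)c3ccc(OCc4ccccc4)c(OC)c3)OC(=O)C2)ccc1OCc1ccccc1 | intermediate
15 | potassium enolate of 14 (C4=C5 enolate) | COc1cc([C@H]2[C@@H]([C@H](O[Si](C(C)C)(C(C)C)C(C)C)c3ccc(OCc4ccccc4)c(OC)c3)OC([O-])=C2)ccc1OCc1ccccc1.[K+] | intermediate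
16 | (3R,4R,5S)-4-Ar-3-hydroxy-5-[(R)-Ar(triisopropylsilyloxy)methyl]oxolan-2-one, 3-OH trans to 4-Ar | COc1cc([C@H]2[C@@H]([C@H](O[Si](C(C)C)(C(C)C)C(C)C)c3ccc(OCc4ccccc4)c(OC)c3)OC(=O)[C@@H]2O)ccc1OCc1ccccc1 | intermediate
17 | (3S,4S,5S)-4-Ar-2-oxo-5-[(R)-Ar(triisopropylsilyloxy)methyl]oxolan-3-yl 4-nitrobenzoate, all-cis | COc1cc([C@H]2[C@@H]([C@H](O[Si](C(C)C)(C(C)C)C(C)C)c3ccc(OCc4ccccc4)c(OC)c3)OC(=O)[C@H]2OC(=O)c2ccc(cc2)[N+](=O)[O-])ccc1OCc1ccccc1 | intermediate
18 | (2S,3R,4S,5R)-3,5-bis(Ar)-5-(triisopropylsilyloxy)pentane-1,2,4-triol | COc1cc([C@H]([C@H](O)CO)[C@H](O)[C@H](O[Si](C(C)C)(C(C)C)C(C)C)c2ccc(OCc3ccccc3)c(OC)c2)ccc1OCc1ccccc1 | intermediate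
19 | 1-O-(4-methylbenzenesulfonyl) derivative of 18 (primary tosylate at C5) | COc1cc([C@H]([C@H](O)COS(=O)(=O)c2ccc(C)cc2)[C@H](O)[C@H](O[Si](C(C)C)(C(C)C)C(C)C)c2ccc(OCc3ccccc3)c(OC)c2)ccc1OCc1ccccc1 | intermediate
20 | (3S,4R,5S)-4-Ar-5-[(R)-Ar(triisopropylsilyloxy)methyl]oxolan-3-ol, all-cis | COc1cc([C@H]2[C@@H]([C@H](O[Si](C(C)C)(C(C)C)C(C)C)c3ccc(OCc4ccccc4)c(OC)c3)OC[C@H]2O)ccc1OCc1ccccc1 | intermediate
21 | (3S,4R,5S)-4-Ar-5-[(R)-Ar(hydroxy)methyl]oxolan-3-ol | COc1cc([C@H]2[C@@H]([C@H](O)c3ccc(OCc4ccccc4)c(OC)c3)OC[C@H]2O)ccc1OCc1ccccc1 | intermediate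
22 | (3S,4R,5S)-5-[(R)-hydroxy(4-hydroxy-3-methoxyphenyl)methyl]-4-(4-hydroxy-3-methoxyphenyl)oxolan-3-ol | COc1cc([C@H]2[C@@H]([C@H](O)c3ccc(O)c(OC)c3)OC[C@H]2O)ccc1O | target

## Step count and least certain steps

Total: 13 steps. Longest linear sequence: 13 steps (1 to 22); aldehyde 1 enters twice, in steps 1 and 2.

Step 6 (key step). The most likely failure is decomposition competing with a slow oxidation: the carbonyl is flanked by CCl2 and the branched C2, and the very electrophilic dichloroketone can be opened by carboxylate or water, or the product can lose HCl at the benzylic C3–H. Fallback, setting out from 11: zinc in acetic acid removes both chlorines first and gives the cis-3-Ar-2-[Ar(triisopropylsilyloxy)methyl]cyclobutanone F1. Baeyer–Villiger oxidation of F1 (mCPBA, NaHCO3) then relies on the secondary C2 migrating in preference to the methylene C4 and gives lactone 14, where the route is rejoined.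

Step 5. The most likely failure is poor or reversed facial selectivity, because the two alkene faces differ only in carrying an aryl or a silyloxy group; ionisation of the doubly activated allylic benzylic silyl ether by ZnCl2 is the second concern. Fallback, setting out from 4 and 1 and returning at 21:
- Step 2 is run with (R)-BINOL to give the enantiomeric (1S)-propargylic alcohol F2, which is silylated to F3 and semihydrogenated to the (1R,2Z)-alkene F4.
- Cycloaddition on the face that proved preferred gives cyclobutanone F5, which has the ring configuration of 11 and the opposite configuration at C1'.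
- Steps 6 to 12, unchanged, lead through the Criegee adduct F6 to the dichlorolactone F7, the lactone F8, its potassium enolate F9, the trans-hydroxy lactone F10, the all-cis nitrobenzoate F11, the triol F12, its primary tosylate F13, the silylated oxolanol F14 and the C1'-epimeric diol F15.
- Activated MnO2 oxidises only the benzylic C1' alcohol of F15 to the aryl ketone F16. Zn(BH4)2 in Et2O then reduces F16 under chelation between the ketone oxygen and O1, hydride entering on the side away from C3, to give the anti carbinol 21.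

Step 9. The most likely failure is incomplete inversion: the carboxylate must enter on the ring face that carries the aryl group and the side chain, so displacement may be slow and an acyloxyphosphonium pathway with retention can intrude. Fallback, setting out from 16 and returning at 20:
- LiBH4 gives the C4-epimeric triol F17.
- TsCl in pyridine closes the ring through the primary tosylate F18 to the trans oxolanol F19.
- Buffered Dess–Martin periodinane gives the oxolan-3-one F20, which is the same compound as A2.
- LiBH(s-Bu)3 at −78 °C delivers hydride on the face away from the aryl group and the side chain, so the hydroxyl ends cis, giving 20.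

Step 11. The most likely failure is ring closure by the wrong hydroxyl (the C4 hydroxyl closing on C5 to an epoxide) or sulfonylation of a secondary hydroxyl, since three free hydroxyls compete and the C2 hydroxyl is hindered. Fallback, setting out from 17 and returning at 21:
- NaN3 in MeOH cleaves the nitrobenzoate to the cis-hydroxy lactone F21.
- TBSOTf and 2,6-lutidine give the silyl ether F22.
- LiBH4 gives the 1,4-diol F23.
- TsCl in pyridine, through the tosylate F24, can now close only to the bis-silylated oxolane F25.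
- Bu4NF removes both silyl groups to give 21.

Further compounds

F1 | step 6 | cis-3-Ar-2-[Ar(triisopropylsilyloxy)methyl]cyclobutan-1-one (dechlorinated 11) | COc1cc([C@H]2[C@@H]([C@H](O[Si](C(C)C)(C(C)C)C(C)C)c3ccc(OCc4ccccc4)c(OC)c3)C(=O)C2)ccc1OCc1ccccc1
F2 | step 5 | (1S)-1,3-bis(Ar)prop-2-yn-1-ol (enantiomer of 6) | COc1cc(C#C[C@@H](O)c2ccc(OCc3ccccc3)c(OC)c2)ccc1OCc1ccccc1
F3 | step 5 | triisopropylsilyl ether of F2 (enantiomer of 7) | COc1cc(C#C[C@@H](O[Si](C(C)C)(C(C)C)C(C)C)c2ccc(OCc3ccccc3)c(OC)c2)ccc1OCc1ccccc1
F4 | step 5 | (1R,2Z)-1,3-bis(Ar)prop-2-en-1-yl triisopropylsilyl ether (enantiomer of 8) | COc1cc(/C=C\[C@@H](O[Si](C(C)C)(C(C)C)C(C)C)c2ccc(OCc3ccccc3)c(OC)c2)ccc1OCc1ccccc1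
F5 | step 5 | C1' epimer of cyclobutanone 11 | COc1cc([C@H]2[C@@H]([C@@H](O[Si](C(C)C)(C(C)C)C(C)C)c3ccc(OCc4ccccc4)c(OC)c3)C(=O)C2(Cl)Cl)ccc1OCc1ccccc1
F6 | step 5 | C1' epimer of Criegee adduct 12 | COc1cc([C@H]2[C@@H]([C@@H](O[Si](C(C)C)(C(C)C)C(C)C)c3ccc(OCc4ccccc4)c(OC)c3)C(O)(OOC(=O)c3cccc(Cl)c3)C2(Cl)Cl)ccc1OCc1ccccc1
F7 | step 5 | C1' epimer of dichlorolactone 13 | COc1cc([C@H]2[C@@H]([C@@H](O[Si](C(C)C)(C(C)C)C(C)C)c3ccc(OCc4ccccc4)c(OC)c3)OC(=O)C2(Cl)Cl)ccc1OCc1ccccc1
F8 | step 5 | C1' epimer of lactone 14 | COc1cc([C@H]2[C@@H]([C@@H](O[Si](C(C)C)(C(C)C)C(C)C)c3ccc(OCc4ccccc4)c(OC)c3)OC(=O)C2)ccc1OCc1ccccc1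
F9 | step 5 | C1' epimer of potassium enolate 15 | COc1cc([C@H]2[C@@H]([C@@H](O[Si](C(C)C)(C(C)C)C(C)C)c3ccc(OCc4ccccc4)c(OC)c3)OC([O-])=C2)ccc1OCc1ccccc1.[K+]
F10 | step 5 | C1' epimer of trans-hydroxy lactone 16 | COc1cc([C@H]2[C@@H]([C@@H](O[Si](C(C)C)(C(C)C)C(C)C)c3ccc(OCc4ccccc4)c(OC)c3)OC(=O)[C@@H]2O)ccc1OCc1ccccc1
F11 | step 5 | C1' epimer of nitrobenzoate 17 | COc1cc([C@H]2[C@@H]([C@@H](O[Si](C(C)C)(C(C)C)C(C)C)c3ccc(OCc4ccccc4)c(OC)c3)OC(=O)[C@H]2OC(=O)c2ccc(cc2)[N+](=O)[O-])ccc1OCc1ccccc1
F12 | step 5 | C1' epimer of triol 18 | COc1cc([C@H]([C@H](O)CO)[C@H](O)[C@@H](O[Si](C(C)C)(C(C)C)C(C)C)c2ccc(OCc3ccccc3)c(OC)c2)ccc1OCc1ccccc1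
F13 | step 5 | C1' epimer of tosylate 19 | COc1cc([C@H]([C@H](O)COS(=O)(=O)c2ccc(C)cc2)[C@H](O)[C@@H](O[Si](C(C)C)(C(C)C)C(C)C)c2ccc(OCc3ccccc3)c(OC)c2)ccc1OCc1ccccc1
F14 | step 5 | C1' epimer of oxolanol 20 | COc1cc([C@H]2[C@@H]([C@@H](O[Si](C(C)C)(C(C)C)C(C)C)c3ccc(OCc4ccccc4)c(OC)c3)OC[C@H]2O)ccc1OCc1ccccc1
F15 | step 5 | C1' epimer of diol 21 | COc1cc([C@H]2[C@@H]([C@@H](O)c3ccc(OCc4ccccc4)c(OC)c3)OC[C@H]2O)ccc1OCc1ccccc1
F16 | step 5 | all-cis 2-aroyl-3-Ar-oxolan-4-ol (target numbering; C1' ketone) | COc1cc([C@H]2[C@@H](C(=O)c3ccc(OCc4ccccc4)c(OC)c3)OC[C@H]2O)ccc1OCc1ccccc1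
F17 | step 9 | C4 epimer of triol 18 (from 16) | COc1cc([C@H]([C@@H](O)CO)[C@H](O)[C@H](O[Si](C(C)C)(C(C)C)C(C)C)c2ccc(OCc3ccccc3)c(OC)c2)ccc1OCc1ccccc1
F18 | step 9 | primary tosylate of F17 | COc1cc([C@H]([C@@H](O)COS(=O)(=O)c2ccc(C)cc2)[C@H](O)[C@H](O[Si](C(C)C)(C(C)C)C(C)C)c2ccc(OCc3ccccc3)c(OC)c2)ccc1OCc1ccccc1
F19 | step 9 | C4 epimer of oxolanol 20 (4-OH trans to 3-Ar, target numbering) | COc1cc([C@H]2[C@@H]([C@H](O[Si](C(C)C)(C(C)C)C(C)C)c3ccc(OCc4ccccc4)c(OC)c3)OC[C@@H]2O)ccc1OCc1ccccc1
F20 | step 9 | cis-3-Ar-2-[(R)-Ar(triisopropylsilyloxy)methyl]oxolan-4-one (target numbering; identical with A2) | COc1cc([C@H]2[C@@H]([C@H](O[Si](C(C)C)(C(C)C)C(C)C)c3ccc(OCc4ccccc4)c(OC)c3)OCC2=O)ccc1OCc1ccccc1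
F21 | step 11 | all-cis 3-hydroxy lactone (17 without the nitrobenzoyl group) | COc1cc([C@H]2[C@@H]([C@H](O[Si](C(C)C)(C(C)C)C(C)C)c3ccc(OCc4ccccc4)c(OC)c3)OC(=O)[C@H]2O)ccc1OCc1ccccc1
F22 | step 11 | tert-butyldimethylsilyl ether of F21 | COc1cc([C@H]2[C@@H]([C@H](O[Si](C(C)C)(C(C)C)C(C)C)c3ccc(OCc4ccccc4)c(OC)c3)OC(=O)[C@H]2O[Si](C)(C)C(C)(C)C)ccc1OCc1ccccc1
F23 | step 11 | 1,4-diol from F22 (C5–OH and C2–OH free, C4–OTBS, C1'–OTIPS) | COc1cc([C@H]([C@H](O[Si](C)(C)C(C)(C)C)CO)[C@H](O)[C@H](O[Si](C(C)C)(C(C)C)C(C)C)c2ccc(OCc3ccccc3)c(OC)c2)ccc1OCc1ccccc1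
F24 | step 11 | primary tosylate of F23 | COc1cc([C@H]([C@H](O[Si](C)(C)C(C)(C)C)COS(=O)(=O)c2ccc(C)cc2)[C@H](O)[C@H](O[Si](C(C)C)(C(C)C)C(C)C)c2ccc(OCc3ccccc3)c(OC)c2)ccc1OCc1ccccc1
F25 | step 11 | all-cis oxolane with C4–OTBS and C1'–OTIPS | COc1cc([C@H]2[C@@H]([C@H](O[Si](C(C)C)(C(C)C)C(C)C)c3ccc(OCc4ccccc4)c(OC)c3)OC[C@H]2O[Si](C)(C)C(C)(C)C)ccc1OCc1ccccc1
A1 | alternative 1 | 1-Ar-1-diazo-3-{(2R)-2-Ar-2-[(triisopropylsilyl)oxy]ethoxy}propan-2-one | COc1cc(C(=[N+]=[N-])C(=O)COC[C@H](O[Si](C(C)C)(C(C)C)C(C)C)c2ccc(OCc3ccccc3)c(OC)c2)ccc1OCc1ccccc1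
A2 | alternative 1 | cis-3-Ar-2-[(R)-Ar(triisopropylsilyloxy)methyl]oxolan-4-one (target numbering) | COc1cc([C@H]2[C@@H]([C@H](O[Si](C(C)C)(C(C)C)C(C)C)c3ccc(OCc4ccccc4)c(OC)c3)OCC2=O)ccc1OCc1ccccc1
A3 | alternative 2 | cis-2-Ar-3-(tert-butyldimethylsilyloxy)oxetane | COc1cc([C@H]2OC[C@H]2O[Si](C)(C)C(C)(C)C)ccc1OCc1ccccc1
A4 | alternative 2 | 1-Ar-2-diazoethan-1-one | COc1cc(C(=O)C=[N+]=[N-])ccc1OCc1ccccc1
A5 | alternative 2 | all-cis 2-aroyl-3-Ar-4-(tert-butyldimethylsilyloxy)oxolane | COc1cc([C@H]2[C@@H](C(=O)c3ccc(OCc4ccccc4)c(OC)c3)OC[C@H]2O[Si](C)(C)C(C)(C)C)ccc1OCc1ccccc1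
A6 | alternative 3 | [(2Z)-3-Ar-prop-2-en-1-yl]dimethyl(phenyl)silane | COc1cc(/C=C\C[Si](C)(C)c2ccccc2)ccc1OCc1ccccc1
A7 | alternative 3 | (2R)-2-Ar-2-(tert-butyldimethylsilyloxy)acetaldehyde | O=C[C@H](O[Si](C)(C)C(C)(C)C)c1ccc(OCc2ccccc2)c(OC)c1
A8 | alternative 3 | all-cis 2-[Ar(tert-butyldimethylsilyloxy)methyl]-3-Ar-4-[dimethyl(phenyl)silyl]oxolane | COc1cc([C@H]2[C@@H]([C@H](O[Si](C)(C)C(C)(C)C)c3ccc(OCc4ccccc4)c(OC)c3)OC[C@H]2[Si](C)(C)c2ccccc2)ccc1OCc1ccccc1
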